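The numbers of this flask stand for no real mixture, and the outcome is calculated.

One enzyme has 9900 turnovers in it over 30 s if it sits as complex the whole time, and that count is the budget of this ledger. Enzyme comes back after each turnover and starting material does not, so starting material is the limiting reagent, and you keep its books.

the same everywhere: enzyme 0.50 µM; time 30 s
- larch: starting material 5.0 mM
- alder: starting material 15 mM
- maple: starting material 50 mM

    complex ⇌ enzyme + target (K1 = 0.0044 M, k1 = 330 s⁻¹)
    starting material + enzyme ⇌ complex (K2 = 95 M⁻¹, k2 = 8.2 × 10⁵ M⁻¹ s⁻¹)
    starting material + target → side product (k3 = 11 M⁻¹ s⁻¹)

- [target] at the end for larch, alder, maple, in this order
- how that number moves from the first to the last of them (hardly changes / rises, then falls / rises all the way / falls, then rises / falls all the way)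

- percentages count the starting material that a species holds: one side product counts as two
- "hardly changes" means that all values lie within two and a half points (for a concentration: within two and a half percent of the largest)
- run time (larch): 30 s

How much of the budget gets used depends on the load. Enzyme enters complex at 8.2 × 10⁵ M⁻¹ s⁻¹ times [starting material]. Complex leaves by two exits, back at 8630 s⁻¹ and forward at 330 s⁻¹. Set entry equal to exits, with [target] small. The sum of the exits over the entry constant is the half-load (the Michaelis constant), 10.9 mM. At that [starting material], half of the enzyme is complex. The complex share is then [starting material] over [starting material] plus the half-load.

Now my own books for maple. The share at the charge is 82.1 %, so I book 8120 turnovers per enzyme, and 4.06 mM passing to target. That is the first entry.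

The second entry is the side reaction. It catches target at 0.550 s⁻¹, a time constant of 1.82 s, so I book each target as caught. One side product holds two starting materials, so the books lose 8.12 mM and keep 41.9 mM, which is 83.8 % of the charge.

The third entry is the target still standing. Making equals catching, [starting material] cancels, and with the way back left out, maple holds 0.284 mM. Complex holds 0.50 µM at the most, so it gets no entry. Each standing target was booked as caught, so one starting material goes back for each, and my books for maple close with 42.2 mM of starting material.

In larch the same count spends 3.11 mM of 5.0 mM. I can't hold its share at the opening value, so my ledger stops there, and I commit to maple's figure and no other.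

The forecast gives 0.55 mM, 0.59 mM and 0.275 mM, with the shape rises, then falls, and says of maple that “side-reaction scavenging is fast”.

The flasks give 0.551 mM, 0.578 mM and 0.274 mM, so the shape is rises, then falls, with the turn at a [starting material] of 9.4 mM. In maple 85 % of the charge stands unbound at the end, 42.4 mM, and the half-load turns that into a complex share of 79.5 %, where the flask holds 79.5 %. In alder the same rule on 10.7 mM gives 49.5 %, where the flask holds 49.6 %. In larch at 12.2 s, target is still made 1.97 times faster than it is used up, each step taken net. At that moment in larch, target falls back at 0.56 times the rate at which it goes on.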